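**Retrosynthetic overview**

- The target is the acetate of a threo-(7R,8R) 8-O-4' neolignan. Numbering: C7 is the benzylic CH(OAc) on ring A (3,4,5-trimethoxyphenyl), C8 is the adjacent CH(CH3)–O, C9 is the methyl, and ring B is the 2,6-dimethoxy-4-[(E)-propenyl]phenyl ether.
- The strategy rests on the C8–O–C4' aryl ether together with the C7–O bond. The ether oxygen is the phenol oxygen of one 2,6-dimethoxy-4-propenylphenol, and C7/C8/C9 are the propenyl carbons of a second, so the skeleton is a homodimer of that phenol plus one O-methyl (ring A, C4) and one acetyl.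
- Disconnections, backwards: the C7–OAc ester; the C7/C8 configuration (C7 ketone, asymmetric transfer hydrogenation under dynamic kinetic resolution); the ring A C4–OMe; the C8–O and C7–O bonds (oxidative phenol coupling with water trapping of the quinone methide); allyl-to-propenyl isomerisation.
- No ring is formed: rings A and B both come intact from 4-allyl-2,6-dimethoxyphenol.

Key step: step 2

Remark on the chemistry: the coupling product and the two compounds after it are racemic, so C7 and C8 carry no descriptor in those SMILES; 4-allyl-2,6-dimethoxyphenol, iodomethane and acetic anhydride are taken as commercial.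

**Step 1**
Reactants: 1 4-allyl-2,6-dimethoxyphenol
Product: 2 (E)-2,6-dimethoxy-4-(prop-1-en-1-yl)phenol
Conditions: RuCl2(PPh3)3 (1 mol%), toluene, 110 °C; crystallisation
Reagents that add atoms: none
Why: Transition-metal-catalysed allylbenzene isomerisation, in which a ruthenium hydride moves the terminal double bond into conjugation with the ring by reversible hydrometalation/β-hydride elimination; the conjugated (E)-alkene is the thermodynamic product, the free phenol is tolerated, and residual (Z)-isomer should be removed by crystallisation.

**Step 2**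
Reactants: 2 (E)-2,6-dimethoxy-4-(prop-1-en-1-yl)phenol (two molecules)
Product: 4 1-(4-hydroxy-3,5-dimethoxyphenyl)-2-[2,6-dimethoxy-4-((E)-prop-1-en-1-yl)phenoxy]propan-1-ol (racemic threo/erythro mixture), via para-quinone methide 3 (not isolated)
Conditions: Ag2O (0.5 equiv per phenol), acetone/H2O (5:1), 0.02 M, rt, dark; filter, then cat. TsOH·H2O, rt; unreacted 2 recovered
Reagents that add atoms: water, O
Why: Ag2O should remove one electron and one proton from the phenol of 2 to give a phenoxyl radical with spin density on the phenol oxygen, on the ortho and para ring carbons and on C8 of the propenyl chain; combination of the oxygen of one radical with C8 of a second forms the C8–O bond and leaves the C8-bearing unit as para-quinone methide 3, to which water adds at C7 (acid-assisted 1,6-addition), restoring ring A as a free phenol and forming the C7–O bond. The closest known reaction type is the biomimetic dehydrogenative dimerisation of 4-propenylphenols and 4-hydroxycinnamyl alcohols to 8-O-4' dimers with Ag2O, FeCl3 or peroxidase/H2O2. No ring is closed. C8 and C7 form without facial control, so 4 should be a racemic threo/erythro mixture, which is acceptable because C7 is erased at the ketone stage and both centres are set in step 5. The selectivity needed is O–C8 coupling over C8–C5' and C8–C8' coupling: both carbons ortho to the phenol oxygen carry methoxy groups, which blocks productive ring-carbon coupling, while C8–C8' dimers remain the main competitor and are to be removed by chromatography. One oxidising equivalent per phenol, high dilution and a large excess of water should limit further oxidation of the phenolic product and addition of phenol 2 instead of water to 3.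

**Step 3**
Reactants: 4 1-(4-hydroxy-3,5-dimethoxyphenyl)-2-[2,6-dimethoxy-4-((E)-prop-1-en-1-yl)phenoxy]propan-1-ol (racemic threo/erythro mixture); 5 iodomethane
Product: 6 2-[2,6-dimethoxy-4-((E)-prop-1-en-1-yl)phenoxy]-1-(3,4,5-trimethoxyphenyl)propan-1-ol (racemic threo/erythro mixture)
Conditions: MeI (1.5 equiv), K2CO3, acetone, 50 °C
Reagents that add atoms: iodomethane 5, CI
Why: Williamson ether synthesis, in which K2CO3 deprotonates only the ring A phenol and not the secondary benzylic alcohol, so methylation should occur at the C4 oxygen of ring A alone and the stereoisomer mixture is carried on unchanged.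

**Step 4**
Reactants: 6 2-[2,6-dimethoxy-4-((E)-prop-1-en-1-yl)phenoxy]-1-(3,4,5-trimethoxyphenyl)propan-1-ol (racemic threo/erythro mixture)
Product: 7 2-[2,6-dimethoxy-4-((E)-prop-1-en-1-yl)phenoxy]-1-(3,4,5-trimethoxyphenyl)propan-1-one (racemic)
Conditions: Dess–Martin periodinane (1.3 equiv), CH2Cl2, 0 °C to rt; aq. Na2S2O3/NaHCO3 work-up
Reagents that add atoms: none
Why: Dess–Martin oxidation of the secondary benzylic alcohol under near-neutral conditions should leave the electron-rich (E)-propenyl arene and the aryl ethers untouched; both diastereomers of 6 converge on one racemic ketone in which C7 is no longer a stereocentre and C8 is epimerisable.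

**Step 5**
Reactants: 7 2-[2,6-dimethoxy-4-((E)-prop-1-en-1-yl)phenoxy]-1-(3,4,5-trimethoxyphenyl)propan-1-one (racemic)
Product: 8 (1R,2R)-2-[2,6-dimethoxy-4-((E)-prop-1-en-1-yl)phenoxy]-1-(3,4,5-trimethoxyphenyl)propan-1-ol
Conditions: RuCl(p-cymene)[(S,S)-TsDPEN] (2 mol%), HCO2H/DBU, DMF, 40 °C
Reagents that add atoms: none
Why: Noyori-type asymmetric transfer hydrogenation under dynamic kinetic resolution, in which DBU should racemise C8 through the enolate of the α-aryloxy aryl ketone faster than reduction, the (S,S)-ligand delivers hydride to the carbonyl face that gives 7R (the facial sense of acetophenone to (S)-1-phenylethanol, the descriptor changing only because C8 outranks the aryl group), and the 8R ketone reacts faster because it can place the aryloxy group anti to the incoming hydride (polar Felkin–Anh arrangement in the outer-sphere transition state), so the threo (7R,8R) alcohol should result, as in the reduction of racemic benzoin to (R,R)-hydrobenzoin with the same catalyst.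

**Step 6**
Reactants: 8 (1R,2R)-2-[2,6-dimethoxy-4-((E)-prop-1-en-1-yl)phenoxy]-1-(3,4,5-trimethoxyphenyl)propan-1-ol; 9 acetic anhydride
Product: 10 (1R,2R)-2-[2,6-dimethoxy-4-((E)-prop-1-en-1-yl)phenoxy]-1-(3,4,5-trimethoxyphenyl)propyl acetate (target)
Conditions: Ac2O, pyridine, DMAP (cat.), CH2Cl2, rt
Reagents that add atoms: acetic anhydride 9, CC(=O)OC(C)=O
Why: DMAP-catalysed O-acylation of the secondary alcohol takes place at oxygen, so C7 keeps its configuration and C8 is not touched, giving the target acetate.

**Compound list**

1 | 4-allyl-2,6-dimethoxyphenol | C=CCc1cc(OC)c(O)c(OC)c1 | starting material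
2 | (E)-2,6-dimethoxy-4-(prop-1-en-1-yl)phenol | C/C=C/c1cc(OC)c(O)c(OC)c1 | intermediate
3 | 4-{2-[2,6-dimethoxy-4-((E)-prop-1-en-1-yl)phenoxy]propylidene}-2,6-dimethoxycyclohexa-2,5-dien-1-one (para-quinone methide, racemic at C8, not isolated) | C/C=C/c1cc(OC)c(OC(C)C=C2C=C(OC)C(=O)C(OC)=C2)c(OC)c1 | intermediate
4 | 1-(4-hydroxy-3,5-dimethoxyphenyl)-2-[2,6-dimethoxy-4-((E)-prop-1-en-1-yl)phenoxy]propan-1-ol (racemic threo/erythro mixture; C7 and C8 left open) | C/C=C/c1cc(OC)c(OC(C)C(O)c2cc(OC)c(O)c(OC)c2)c(OC)c1 | intermediate
5 | iodomethane | CI | starting material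
6 | 2-[2,6-dimethoxy-4-((E)-prop-1-en-1-yl)phenoxy]-1-(3,4,5-trimethoxyphenyl)propan-1-ol (racemic threo/erythro mixture; C7 and C8 left open) | C/C=C/c1cc(OC)c(OC(C)C(O)c2cc(OC)c(OC)c(OC)c2)c(OC)c1 | intermediate
7 | 2-[2,6-dimethoxy-4-((E)-prop-1-en-1-yl)phenoxy]-1-(3,4,5-trimethoxyphenyl)propan-1-one (racemic; C8 left open) | C/C=C/c1cc(OC)c(OC(C)C(=O)c2cc(OC)c(OC)c(OC)c2)c(OC)c1 | intermediate
8 | (1R,2R)-2-[2,6-dimethoxy-4-((E)-prop-1-en-1-yl)phenoxy]-1-(3,4,5-trimethoxyphenyl)propan-1-ol (7R,8R, threo) | C/C=C/c1cc(OC)c(O[C@H](C)[C@H](O)c2cc(OC)c(OC)c(OC)c2)c(OC)c1 | intermediate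
9 | acetic anhydride | CC(=O)OC(C)=O | starting material
10 | (1R,2R)-2-[2,6-dimethoxy-4-((E)-prop-1-en-1-yl)phenoxy]-1-(3,4,5-trimethoxyphenyl)propyl acetate (CNP0258605.1) | C/C=C/c1cc(OC)c(O[C@H](C)[C@H](OC(C)=O)c2cc(OC)c(OC)c(OC)c2)c(OC)c1 | target

**Step count and risks**

Total step count: 6. Longest linear sequence: 6 steps (1 to 10; two molecules of 2 are joined in step 2).

Steps most likely to fail:

1. Step 2. The radical coupling may partition mainly into C8–C8' dimers and further-oxidised oligomers instead of the O–C8 dimer, or phenol 2 may add to the quinone methide in place of water. The fallback builds the C8–O bond by polar chemistry; it sets out from 2 and comes back to the route at 7. Commercial 1-(3,4,5-trimethoxyphenyl)propan-1-one F1 would be α-brominated with CuBr2 in refluxing EtOAc/CHCl3 to racemic 2-bromo-1-(3,4,5-trimethoxyphenyl)propan-1-one F2. The potassium phenoxide of 2 (K2CO3, butanone, 60 °C) should then displace bromide by SN2 to give racemic ketone 7 directly. Ring A already carries its three methoxy groups, so steps 2 to 4 are bypassed and the route continues at step 5.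

2. Step 5. Epimerisation of C8 may be slower than hydride transfer, so that the reduction becomes a plain kinetic resolution and erythro alcohol accompanies the product, or the substrate bias may be too weak for good threo selectivity. The fallback is a classical resolution; it sets out from 6 and comes back at 8. The threo racemate of 6 would be separated from the erythro racemate by chromatography, the erythro fraction being returned through step 4 and an achiral NaBH4 reduction. Acylation with (1S)-camphanic chloride (Et3N, DMAP, CH2Cl2) should give two diastereomeric esters, (1R,2R)-2-[2,6-dimethoxy-4-((E)-prop-1-en-1-yl)phenoxy]-1-(3,4,5-trimethoxyphenyl)propyl (1S,4R)-camphanate F3 and its (1S,2S)-configured diastereomer, the (1S,2S)-propyl (1S,4R)-camphanate F4. These would be separated by crystallisation or chromatography and assigned by X-ray crystallography. LiOH in THF/MeOH/H2O should cleave F3 to 8, which rejoins the route at step 6; F4 can be hydrolysed and recycled through step 4.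

3. Step 4. The hypervalent iodine reagent may attack the electron-rich propenyl arene, or oxidation of the hindered alcohol may be sluggish. The fallback oxidises while the ring A phenol is still free; it sets out from 4 and comes back at 7. DDQ (1.05 equiv, 1,4-dioxane, rt) should oxidise the 4-hydroxybenzylic alcohol of 4 by phenol-assisted hydride abstraction, much faster than it reacts with the non-phenolic ring B, to give racemic 1-(4-hydroxy-3,5-dimethoxyphenyl)-2-[2,6-dimethoxy-4-((E)-prop-1-en-1-yl)phenoxy]propan-1-one F5. MeI/K2CO3 in DMF should then methylate the phenol to give 7, so that steps 3 and 4 are replaced.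

**Further compounds**

F1 | step 2 | 1-(3,4,5-trimethoxyphenyl)propan-1-one | CCC(=O)c1cc(OC)c(OC)c(OC)c1
F2 | step 2 | 2-bromo-1-(3,4,5-trimethoxyphenyl)propan-1-one (racemic) | CC(Br)C(=O)c1cc(OC)c(OC)c(OC)c1
F3 | step 5 | (1R,2R)-2-[2,6-dimethoxy-4-((E)-prop-1-en-1-yl)phenoxy]-1-(3,4,5-trimethoxyphenyl)propyl (1S,4R)-4,7,7-trimethyl-3-oxo-2-oxabicyclo[2.2.1]heptane-1-carboxylate | C/C=C/c1cc(OC)c(O[C@H](C)[C@H](OC(=O)[C@@]34CC[C@@](C)(C(=O)O3)C4(C)C)c2cc(OC)c(OC)c(OC)c2)c(OC)c1
F4 | step 5 | (1S,2S)-2-[2,6-dimethoxy-4-((E)-prop-1-en-1-yl)phenoxy]-1-(3,4,5-trimethoxyphenyl)propyl (1S,4R)-4,7,7-trimethyl-3-oxo-2-oxabicyclo[2.2.1]heptane-1-carboxylate | C/C=C/c1cc(OC)c(O[C@@H](C)[C@@H](OC(=O)[C@@]34CC[C@@](C)(C(=O)O3)C4(C)C)c2cc(OC)c(OC)c(OC)c2)c(OC)c1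
F5 | step 4 | 1-(4-hydroxy-3,5-dimethoxyphenyl)-2-[2,6-dimethoxy-4-((E)-prop-1-en-1-yl)phenoxy]propan-1-one (racemic) | C/C=C/c1cc(OC)c(OC(C)C(=O)c2cc(OC)c(O)c(OC)c2)c(OC)c1
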